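## Structural features

The target is a monocyclic 2,3,4-trisubstituted tetrahydrofuran (O1, C2, C3, C4, C5H2). C2 carries a 3-hydroxy-4-methoxyphenyl group, C3 a hydroxymethyl group (C9), and C4 a 3-hydroxy-4-methoxybenzoyl group through the C7′ ketone. The three stereocentres C2, C3 and C4 are contiguous and all-trans, (2S,3R,4S), and the two aromatic halves have the same substitution pattern. C4 is α to the ketone and β to the ring oxygen, so base can epimerise it or open O1–C5 by retro-oxa-Michael cleavage. C2 is a para-methoxybenzylic ether that acid can ionise, the C9 alcohol is γ to the ketone, and the guaiacol-type phenols do not tolerate oxidants such as periodate. C4 can be corrected thermodynamically, but C2 and C3 cannot once C9 is an alcohol, so the real difficulty is the absolute configuration at C2 together with the 2,3-trans relationship. The key step uses two facts: O1–C5–C4–C7′ is the oxa-Michael adduct of an aryl vinyl ketone, and C3 can be the substituted terminus of an allyl unit whose other two carbons (C9 and a disposable C10) appear as a vinyl group. An allylpalladium zwitterion carrying the C2 alkoxide therefore closes O1–C5 and C3–C4 in one operation, while the C2–O1 bond and the absolute configuration pass through untouched.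

## Logic of the disconnections

14 ⇐ 13. Only the two aryl O–Si bonds are cut. The phenols stay masked to the end because free guaiacols would not survive periodate, alkoxide or Grignard conditions. Triisopropylsilyl is preferred to tert-butyldimethylsilyl: aryl ethers of the latter are lost quickly in alkaline media and can transfer silicon to an alkoxide, and both hazards occur earlier in the route. The forward step must remove silicon without enolising C4, hence buffered fluoride.

13 ⇐ 12 ⇐ 11. The C9 alcohol is traced to the C9 aldehyde and this to a C9=C10 alkene that is cleaved in the forward sense. With a vinyl group on C3 this carbon becomes an allyl terminus, which the key step needs. The forward steps need a buffered cleavage and a hydride that reduces the aldehyde but not the C7′ ketone. 12 must be handled only briefly, because C3 and C4 are both enolisable there.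

11 ⇐ 7 + 10. The bonds cut are O1–C5 and C3–C4. This removes the ring and two stereocentres (C3, C4) at once and splits the molecule into two halves built on the same aromatic unit. The C2–O1 bond is not cut, so 7 alone brings in the absolute configuration. The stereodescriptors were checked along the route and are consistent: the benzylic centre is R in 7 and C2 is S in 11, and C3 is S in 11 and 12 but R in 13 and 14, in each case the same arrangement in space under a changed CIP ranking. The centre at the vinyl-bearing carbon of 7 is erased on ionisation, so either diastereomer of 7 would serve; the cis isomer is used because the shortest route delivers it. The forward step must attack the substituted allyl terminus, select 2,3-trans from an equilibrating allyl complex, capture a singly activated acceptor, and leave C4 trans.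

7 ⇐ 6. The two carbonate C–O bonds are cut, leaving the unprotected ene-diol. The leaving group for palladium and the latent alkoxide are thus installed in one non-acidic step. The carbonyl transfer must not ionise the para-alkoxybenzylic C–O bond.

6 ⇐ 2 + 3. The benzylic C–C bond (C2–C3 of the target) is cut. A reagent-controlled allylboration sets C2, the one centre that matters. The γ-boryl reagent supplies the second oxygen by C–B oxidation, so no acetal has to be removed from an acid-labile para-alkoxybenzylic alcohol; this is the reason for preferring it to an alkoxyallylboration, and it is allowed because the anti relationship it gives is irrelevant. The step needs high facial control on an electron-rich aldehyde and an oxidative work-up that spares the aryl silyl ether.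

10 ⇐ 9 ⇐ 2 + 8. The C7′ ketone is traced to the carbinol, and the bond between C7′ and the future C4 is cut to aldehyde and vinyl nucleophile. 2 then serves both halves, which saves a protection step and a starting material compared with an acetophenone route, and the enone is released under neutral conditions just before use. The oxidation must be mild enough not to polymerise 10.

2 ⇐ 1. One O–Si bond is cut, leading back to the commercial phenol aldehyde.

## Other disconnections considered

Alternative 1: The cut is O1–C2 and C4–C5. C2, C3 and C4 come from cyclopropane A1 (aryl on C2, silyloxymethyl on C3, geminal diester on C4) and O1–C5 from formaldehyde A2. In the forward step Sn(OTf)2 binds the diester of A1, the polarised C2–C4 bond opens, the oxygen of A2 bonds to C2, and the malonate carbon closes on the carbonyl carbon of A2 to give diester A3.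
- In favour: Lewis-acid (3+2) annulation of aryl cyclopropane-1,1-diesters with aldehydes is dependable. C9 is at its final oxidation level from the start, so no vinyl group is degraded and no enolisable aldehyde is passed. C4 is quaternary in A3, which excludes epimerisation and retro-oxa-Michael opening in the following steps. On these points A3 is the better intermediate than 11 or 12.
- Against: this annulation normally proceeds by backside attack at the donor carbon, so 2,3-trans A3 needs the cis isomer of A1 (drawn as such), the harder one to make enantiopure. A para-alkoxy donor favours ionisation over the SN2-like path, which puts C2 at risk. Monomeric A2 is awkward under Lewis acid. After the annulation one ester must be removed and the other converted into the aroyl group, which creates the sensitive β-alkoxy ketone late.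
- Comparison: both plans build one ring and two bonds in a single (3+2) event and are equal there. Stereospecific opening is in principle the better mechanism for C2/C3 than Curtin–Hammett selection, but it is the weaker one for this electron-rich aryl group. The alternative brings in one aryl unit at the key step where the chosen plan brings in both. With the synthesis of A1 and four or more steps after A3 it would be clearly longer than nine steps.

Alternative 2: The cut is C2–C3, made on diazo lactone A4. In A4, C9 (lactone carbonyl) and C7′ (lactone carbinol carbon bearing the second aryl group) are tied together temporarily, and O1 is already present as an aryl-methyl ether on C5. Rh2(OAc)4 converts A4 into a carbene at C3 that inserts into the benzylic C2–H bond, giving the cis-fused bicyclic lactone A5.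
- In favour: 1,5-insertion into an ether-activated benzylic C–H bond is the preferred mode of such carbenes and is intramolecular, so there is no acceptor to polymerise and no bimolecular capture to win; here the alternative is the better. C9 arrives at the acid level and needs only reduction, never passing an epimerisable aldehyde. C3 ends with the target configuration.
- Against: the cis ring fusion puts C4 in the wrong configuration and the new aryl group on the concave face, so C2 and C4 must both be inverted later. C4 can be inverted by base once C7′ is a ketone, but C2 only by acid ionisation of the benzylic ether, which the target tolerates least. The lactone must then be reduced and C7′ oxidised selectively. The carbene may also attack the electron-rich arenes. A4 needs its own enantioselective synthesis of two stereocentres that are both sacrificed later.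
- Comparison: the ring count is equal, but one skeletal bond is formed instead of two. The ring closure is more reliable, the stereochemical outcome less so (two of three centres wrong at first, against none in 11). It is distinctly longer.

Alternative 3: The cut is C2–C3 and C4–C5 in acetal A6, a 2-aryl-4-alkenyl-1,3-dioxolane whose E-alkene carries the pivaloyloxymethyl group (C9) and whose carbinol carbon is the future C7′. SnCl4 opens A6 to the O1=C2 oxocarbenium ion, the alkene terminus C3 bonds to C2 in a chair-like Prins closure, and the ring methylene C5 migrates to the cationic C4. This pinacol shift contracts the ring to the tetrahydrofuran and releases C7′ as the formyl group of aldehyde A7.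
- In favour: all three stereocentres are set in one step, C2/C3 by the chair and C4 as an epimerisable α-formyl centre, and C9 is already at the alcohol level. On both counts it is equal to or better than the chosen plan. The chirality comes from the chiral pool without a stoichiometric chiral reagent, which is better.
- Against: a strong Lewis acid acts on a para-alkoxybenzylic oxocarbenium ion and then on the ionisable C2 ether of A7, and the aryl silyl ether must survive it. Chirality is relayed through a carbinol centre that is destroyed, so any competing boat or oxonia-Cope pathway costs enantiopurity. A6 is drawn with the configuration that a chair with an equatorial alkoxide would require. A7 still lacks the second aryl group, which needs arylation and oxidation at C7′, and the pivalate must then be removed from a base-sensitive β-alkoxy ketone.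
- Comparison: it forms two skeletal bonds and one ring as the chosen step does, plus a third stereocentre. The cationic, intramolecular closure is the safer ring closure than a zwitterionic intermolecular capture. The assembly of A6 and three to four steps after A7 make it longer, and it is linear where the chosen plan is convergent.

Key step: step 6

Assumption (remark on the chemistry): (−)-Ipc2BH, crystallised beforehand from (+)-α-pinene and BH3·SMe2, is treated as a stock reagent. Allylboranes built on this Ipc2B unit are taken to add to the Si face of aryl aldehydes, as the parent allyl reagent does; the antipodal borane is equally available should the sense prove opposite. Ring positions are numbered O1, C2 (aryl), C3, C4 (aroyl), C5 throughout.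

Step 1
Reactants: 1 isovanillin (3-hydroxy-4-methoxybenzaldehyde)
Product: 2 4-methoxy-3-(triisopropylsilyloxy)benzaldehyde
Conditions: TIPSCl, imidazole, DMF, 23 °C
Reagents that add atoms: chlorotriisopropylsilane (TIPSCl), CC(C)[Si](Cl)(C(C)C)C(C)C
Why: Standard imidazole-mediated O-silylation of a phenol; the aldehyde is inert, and the hindered aryl silyl ether is chosen to withstand the mildly basic oxidation of step 2 and the alkoxide of step 6.

Step 2
Reactants: 2 4-methoxy-3-(triisopropylsilyloxy)benzaldehyde; 3 allenylboronic acid pinacol ester
Product: 6 (1R,2S)-1-[4-methoxy-3-(triisopropylsilyloxy)phenyl]but-3-ene-1,2-diol (anti), via (E)-γ-borylallylborane 4 (not isolated), via borinate adduct 5 (not isolated)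
Conditions: (−)-Ipc2BH (1.3 equiv), 3, Et2O, 0 °C; then 2, −78 °C; then NaBO3·4H2O, THF/H2O, 0 → 23 °C
Reagents that add atoms: sodium perborate tetrahydrate (NaBO3·4H2O, oxygen on C2 of 6), [Na+].[O-]OB=O
Why: Hydroboration of the terminal allene π-bond gives the E γ-borylallylborane 4, which adds to 2 through a chair (Zimmerman–Traxler) transition state to give the anti adduct 5; the Ipc2B unit from (+)-α-pinene should direct attack to the Si face and so set the benzylic R centre (Brown anti-diol synthesis). Perborate then oxidises the C–B bond with retention; the allylic centre of 6 is of no later consequence, so even incomplete anti selectivity would be harmless.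

Step 3
Reactants: 6 (1R,2S)-1-[4-methoxy-3-(triisopropylsilyloxy)phenyl]but-3-ene-1,2-diol
Product: 7 (4R,5S)-4-[4-methoxy-3-(triisopropylsilyloxy)phenyl]-5-vinyl-1,3-dioxolan-2-one (cis)
Conditions: CDI (1.5 equiv), CH2Cl2, 23 °C
Reagents that add atoms: 1,1′-carbonyldiimidazole (CDI), O=C(n1ccnc1)n1ccnc1
Why: Carbonyl transfer to a 1,2-diol through the mono-imidazolide, which closes the five-membered carbonate; the medium stays weakly basic, so the para-alkoxybenzylic C–O bond is not ionised and both stereocentres are retained.

Step 4
Reactants: 2 4-methoxy-3-(triisopropylsilyloxy)benzaldehyde; 8 vinylmagnesium bromide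
Product: 9 rac-1-[4-methoxy-3-(triisopropylsilyloxy)phenyl]prop-2-en-1-ol
Conditions: THF, −78 → 0 °C; aq NH4Cl
Reagents that add atoms: none
Why: Grignard 1,2-addition to an aryl aldehyde; the new carbinol centre is racemic and is removed in the next step.

Step 5
Reactants: 9 rac-1-[4-methoxy-3-(triisopropylsilyloxy)phenyl]prop-2-en-1-ol
Product: 10 1-[4-methoxy-3-(triisopropylsilyloxy)phenyl]prop-2-en-1-one
Conditions: activated MnO2 (excess), CH2Cl2, 23 °C; filtered, kept cold with BHT and used at once
Reagents that add atoms: none
Why: MnO2 oxidation of a carbinol that is both allylic and benzylic; the heterogeneous, neutral conditions give a filtrate free of acid or base, which limits polymerisation of the aryl vinyl ketone.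

Step 6
Reactants: 7 (4R,5S)-4-[4-methoxy-3-(triisopropylsilyloxy)phenyl]-5-vinyl-1,3-dioxolan-2-one; 10 1-[4-methoxy-3-(triisopropylsilyloxy)phenyl]prop-2-en-1-one
Product: 11 (2S,3S,4S)-4-[4-methoxy-3-(triisopropylsilyloxy)benzoyl]-2-[4-methoxy-3-(triisopropylsilyloxy)phenyl]-3-vinyltetrahydrofuran (all-trans)
Conditions: Pd(PPh3)4 (5 mol %), 10 (1.5 equiv), THF, 0 → 40 °C, 7 added slowly
Reagents that add atoms: none
Why: Pd(PPh3)4 ionises the allylic C–O bond of 7 anti to the metal and CO2 is lost, leaving a zwitterion with the C2 alkoxide next to a cationic η3-allylpalladium unit; the benzylic C–O bond is never broken, so the R centre of 7 becomes 2S of 11. The alkoxide adds reversibly to the unhindered β-carbon of 10 (O1–C5), and the ketone enolate attacks the proximal allyl terminus anti to palladium (C3–C4) in a 5-exo closure that leaves the other two allyl carbons as the vinyl group; attack at the distal terminus would need a seven-membered ring. The closest known reaction type is the decarboxylative (3+2) cycloaddition of vinylethylene carbonates and vinyl oxiranes with Michael acceptors under zerovalent palladium catalysis. C3: the two allyl faces exchange by η3–η1–η3 isomerisation through the unsubstituted terminus faster than capture, so the centre erased from 7 is reset under Curtin–Hammett control by the C2 aryl group, which takes the pseudo-equatorial site of the envelope and places the allyl unit trans. C4: the enolate should bond through the face that keeps the aroyl group away from the C3 substituent, giving 3,4-trans, and this centre α to the ketone also lies in the thermodynamic well of the all-trans isomer. The step needs branched attack (secured by ring size), capture before the zwitterion isomerises (β-unsubstituted electron-poor 10 in excess, slow addition of 7), and no competing acceptor (hence a dba-free catalyst).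

Step 7
Reactants: 11 (2S,3S,4S)-4-aroyl-2-aryl-3-vinyltetrahydrofuran
Product: 12 (2S,3S,4S)-4-[4-methoxy-3-(triisopropylsilyloxy)benzoyl]-2-[4-methoxy-3-(triisopropylsilyloxy)phenyl]tetrahydrofuran-3-carbaldehyde
Conditions: K2OsO4·2H2O (2 mol %), NaIO4 (4 equiv), 2,6-lutidine (2 equiv), 1,4-dioxane/H2O (3:1), 23 °C; crude 12 taken on without chromatography
Reagents that add atoms: sodium periodate (terminal oxidant, supplies the aldehyde oxygen through the osmate ester), [Na+].[O-]I(=O)(=O)=O
Why: Lemieux–Johnson dihydroxylation and glycol cleavage of the only alkene; 2,6-lutidine buffers the medium so that the keto aldehyde is not enolised, and the silylated arenes, ketone and benzylic ether are inert to periodate.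

Step 8
Reactants: 12 (2S,3S,4S)-4-aroyl-2-aryltetrahydrofuran-3-carbaldehyde
Product: 13 (2S,3R,4S)-3-(hydroxymethyl)-4-[4-methoxy-3-(triisopropylsilyloxy)benzoyl]-2-[4-methoxy-3-(triisopropylsilyloxy)phenyl]tetrahydrofuran
Conditions: NaBH(OAc)3 (3 equiv), AcOH (2 equiv), THF, 0 → 23 °C
Reagents that add atoms: none
Why: Triacetoxyborohydride reduces aldehydes but not ketones, least of all an aryl ketone deactivated by a para-methoxy group; the weakly acidic medium avoids enolate formation, and the 3,4-trans hydroxy ketone cannot close to a strained trans-fused hemiketal.

Step 9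
Reactants: 13 (2S,3R,4S)-bis(triisopropylsilyl) ether
Product: 14 [(3S,4R,5S)-5-(3-hydroxy-4-methoxyphenyl)-4-(hydroxymethyl)oxolan-3-yl](3-hydroxy-4-methoxyphenyl)methanone, i.e. (2S,3R,4S) in the ring numbering used here
Conditions: TBAF (2.5 equiv), AcOH (2.5 equiv), THF, 0 °C
Reagents that add atoms: none
Why: Fluoride cleaves aryl silyl ethers rapidly because phenoxide is a good leaving group; acetic acid protonates the phenoxides at once, so no base strong enough to enolise C4 or trigger retro-oxa-Michael opening is present.

Compound list

1 | isovanillin (3-hydroxy-4-methoxybenzaldehyde) | COc1ccc(C=O)cc1O | starting material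
2 | 4-methoxy-3-(triisopropylsilyloxy)benzaldehyde | COc1ccc(C=O)cc1O[Si](C(C)C)(C(C)C)C(C)C | intermediate
3 | allenylboronic acid pinacol ester | C=C=CB1OC(C)(C)C(C)(C)O1 | starting material
4 | (E)-[3-(4,4,5,5-tetramethyl-1,3,2-dioxaborolan-2-yl)allyl]diisopinocampheylborane, Ipc groups from (+)-α-pinene | CC1(C)OB(/C=C/CB([C@@H]2C[C@@H]3C[C@H]([C@H]2C)C3(C)C)[C@@H]2C[C@@H]3C[C@H]([C@H]2C)C3(C)C)OC1(C)C | intermediate
5 | O-diisopinocampheylboryl derivative of the C2-pinacolboryl analogue of 6, same spatial arrangement as 6 | B(O[C@H](c1ccc(OC)c(O[Si](C(C)C)(C(C)C)C(C)C)c1)[C@H](C=C)B1OC(C)(C)C(C)(C)O1)([C@@H]1C[C@@H]2C[C@H]([C@H]1C)C2(C)C)[C@@H]1C[C@@H]2C[C@H]([C@H]1C)C2(C)C | intermediate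
6 | (1R,2S)-1-[4-methoxy-3-(triisopropylsilyloxy)phenyl]but-3-ene-1,2-diol | O[C@H](c1ccc(OC)c(O[Si](C(C)C)(C(C)C)C(C)C)c1)[C@H](C=C)O | intermediate
7 | (4R,5S)-4-[4-methoxy-3-(triisopropylsilyloxy)phenyl]-5-vinyl-1,3-dioxolan-2-one | O=C1O[C@H](c2ccc(OC)c(O[Si](C(C)C)(C(C)C)C(C)C)c2)[C@H](C=C)O1 | intermediate
8 | vinylmagnesium bromide | C=C[Mg]Br | starting material
9 | rac-1-[4-methoxy-3-(triisopropylsilyloxy)phenyl]prop-2-en-1-ol | C=CC(O)c1ccc(OC)c(O[Si](C(C)C)(C(C)C)C(C)C)c1 | intermediate
10 | 1-[4-methoxy-3-(triisopropylsilyloxy)phenyl]prop-2-en-1-one | C=CC(=O)c1ccc(OC)c(O[Si](C(C)C)(C(C)C)C(C)C)c1 | intermediate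
11 | (2S,3S,4S)-4-[4-methoxy-3-(triisopropylsilyloxy)benzoyl]-2-[4-methoxy-3-(triisopropylsilyloxy)phenyl]-3-vinyltetrahydrofuran | COc1ccc(C(=O)[C@@H]2CO[C@H](c3ccc(OC)c(O[Si](C(C)C)(C(C)C)C(C)C)c3)[C@H]2C=C)cc1O[Si](C(C)C)(C(C)C)C(C)C | intermediate
12 | (2S,3S,4S)-4-[4-methoxy-3-(triisopropylsilyloxy)benzoyl]-2-[4-methoxy-3-(triisopropylsilyloxy)phenyl]tetrahydrofuran-3-carbaldehyde | COc1ccc(C(=O)[C@@H]2CO[C@H](c3ccc(OC)c(O[Si](C(C)C)(C(C)C)C(C)C)c3)[C@H]2C=O)cc1O[Si](C(C)C)(C(C)C)C(C)C | intermediate
13 | (2S,3R,4S)-3-(hydroxymethyl)-4-[4-methoxy-3-(triisopropylsilyloxy)benzoyl]-2-[4-methoxy-3-(triisopropylsilyloxy)phenyl]tetrahydrofuran | COc1ccc(C(=O)[C@@H]2CO[C@H](c3ccc(OC)c(O[Si](C(C)C)(C(C)C)C(C)C)c3)[C@H]2CO)cc1O[Si](C(C)C)(C(C)C)C(C)C | intermediate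
14 | [(3S,4R,5S)-5-(3-hydroxy-4-methoxyphenyl)-4-(hydroxymethyl)oxolan-3-yl](3-hydroxy-4-methoxyphenyl)methanone | COc1ccc(C(=O)[C@@H]2CO[C@H](c3ccc(OC)c(O)c3)[C@H]2CO)cc1O | target

Total step count: 9. Longest linear sequence: 7 steps (steps 1, 2, 3, 6, 7, 8, 9); steps 4 and 5 form the second branch from 2.

Least certain steps

Step 6 (key step). The most likely failure is that the zwitterion isomerises unimolecularly (hydride shift to an aryl allyl ketone, or collapse to a vinyl oxirane or dihydrofuran) faster than it is captured. The enolate of a singly activated acceptor forms reversibly and in low concentration, so the bimolecular path is slow by comparison. Alkoxide-initiated polymerisation of 10 and incomplete 2,3-trans selection are further risks. Incomplete 3,4-trans control alone would be remedied by equilibrating purified 11 with DBU in CH2Cl2, since enolisation or reversible O1–C5 opening affects only C4.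

The fallback makes the acceptor doubly activated, which is the benchmark case for this cycloaddition. It sets out from 2. Addition of lithiated methyl phenyl sulfone should give rac-1-[4-methoxy-3-(triisopropylsilyloxy)phenyl]-2-(phenylsulfonyl)ethanol F1. Dess–Martin oxidation should give the β-keto sulfone F2, and piperidine/acetic acid-mediated condensation with paraformaldehyde the α-methylene β-keto sulfone F3. F3 and 7 under Pd(PPh3)4 should give the 4-aroyl-4-(phenylsulfonyl)-2-aryl-3-vinyltetrahydrofuran F4 through a stabilised sulfonyl enolate. Reductive desulfonylation with SmI2 in THF/MeOH at −78 °C, with protonation of the samarium enolate, returns to the route at 11.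

Step 2. What may go wrong is insufficient facial control with an electron-rich, slowly reacting aldehyde, a second allylboration of 2 by the allylboronate unit of 5, or partial loss of the aryl silyl ether during the oxidative work-up. The fallback is the alkoxyallylboration route from 2. The Z γ-(methoxymethoxy)allylborane, made from allyl methoxymethyl ether, sec-BuLi, (−)-Ipc2BOMe and BF3·OEt2 and worked up with ethanolamine, should give (1R,2R)-2-(methoxymethoxy)-1-[4-methoxy-3-(triisopropylsilyloxy)phenyl]but-3-en-1-ol F5. Acetal removal under buffered conditions (TMSOTf, 2,2′-bipyridyl, then water) gives the syn diol F6, and CDI the trans carbonate F7. F7 replaces 7 in step 6, because both carbonates give the same zwitterion, and the route is rejoined at 11. This is one step longer and exposes a para-alkoxybenzylic alcohol to a Lewis acid, which is why it is not the first choice.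

Step 7. The keto aldehyde may enolise during work-up or on silica, leading to epimerisation at C3 or to β-elimination that opens O1–C2 and would endanger C2 itself. The fallback never isolates 12. Dihydroxylation of 11 with catalytic K2OsO4·2H2O and N-methylmorpholine N-oxide gives the stable 3-(1,2-dihydroxyethyl) compound F8. F8 is cleaved with silica-supported NaIO4 in CH2Cl2 at 0 °C, and the filtrate is treated directly with NaBH(OAc)3, which rejoins the route at 13.

Step 8. The ketone may be over-reduced by intramolecular hydride delivery from the C9 alkoxyborohydride, or the aldehyde may be reduced too slowly. The fallback is a redox detour. NaBH4 in MeOH/CH2Cl2 reduces both carbonyl groups of 12 to the C7′,C9 diol F9 (C7′ epimers). MnO2 then oxidises only the para-alkoxybenzylic carbinol and returns to 13.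

Further compounds

F1 | step 6 | rac-1-[4-methoxy-3-(triisopropylsilyloxy)phenyl]-2-(phenylsulfonyl)ethan-1-ol | OC(CS(=O)(=O)c1ccccc1)c1ccc(OC)c(O[Si](C(C)C)(C(C)C)C(C)C)c1
F2 | step 6 | 1-[4-methoxy-3-(triisopropylsilyloxy)phenyl]-2-(phenylsulfonyl)ethan-1-one | O=C(CS(=O)(=O)c1ccccc1)c1ccc(OC)c(O[Si](C(C)C)(C(C)C)C(C)C)c1
F3 | step 6 | 1-[4-methoxy-3-(triisopropylsilyloxy)phenyl]-2-(phenylsulfonyl)prop-2-en-1-one | C=C(C(=O)c1ccc(OC)c(O[Si](C(C)C)(C(C)C)C(C)C)c1)S(=O)(=O)c1ccccc1
F4 | step 6 | 4-[4-methoxy-3-(triisopropylsilyloxy)benzoyl]-2-[4-methoxy-3-(triisopropylsilyloxy)phenyl]-4-(phenylsulfonyl)-3-vinyltetrahydrofuran, C2 and C3 arranged as in 11, C4 either configuration | COc1ccc(C(=O)C2(S(=O)(=O)c3ccccc3)CO[C@H](c3ccc(OC)c(O[Si](C(C)C)(C(C)C)C(C)C)c3)[C@H]2C=C)cc1O[Si](C(C)C)(C(C)C)C(C)C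
F5 | step 2 | (1R,2R)-2-(methoxymethoxy)-1-[4-methoxy-3-(triisopropylsilyloxy)phenyl]but-3-en-1-ol | O[C@H](c1ccc(OC)c(O[Si](C(C)C)(C(C)C)C(C)C)c1)[C@@H](C=C)OCOC
F6 | step 2 | (1R,2R)-1-[4-methoxy-3-(triisopropylsilyloxy)phenyl]but-3-ene-1,2-diol | O[C@H](c1ccc(OC)c(O[Si](C(C)C)(C(C)C)C(C)C)c1)[C@@H](C=C)O
F7 | step 2 | (4R,5R)-4-[4-methoxy-3-(triisopropylsilyloxy)phenyl]-5-vinyl-1,3-dioxolan-2-one | O=C1O[C@H](c2ccc(OC)c(O[Si](C(C)C)(C(C)C)C(C)C)c2)[C@@H](C=C)O1
F8 | step 7 | 3-(1,2-dihydroxyethyl) analogue of 11, ring centres as in 11, new carbinol centre as a mixture | COc1ccc(C(=O)[C@@H]2CO[C@H](c3ccc(OC)c(O[Si](C(C)C)(C(C)C)C(C)C)c3)[C@H]2C(O)CO)cc1O[Si](C(C)C)(C(C)C)C(C)C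
F9 | step 8 | C7′ carbinol analogue of 13, ring centres as in 13, C7′ as a mixture | COc1ccc(C(O)[C@@H]2CO[C@H](c3ccc(OC)c(O[Si](C(C)C)(C(C)C)C(C)C)c3)[C@H]2CO)cc1O[Si](C(C)C)(C(C)C)C(C)C
A1 | alternative 1 | dimethyl (2R,3R)-2-[3-(tert-butyldimethylsilyloxy)-4-methoxyphenyl]-3-[(tert-butyldimethylsilyloxy)methyl]cyclopropane-1,1-dicarboxylate (cis) | COC(=O)C1(C(=O)OC)[C@@H](c2ccc(OC)c(O[Si](C)(C)C(C)(C)C)c2)[C@H]1CO[Si](C)(C)C(C)(C)C
A2 | alternative 1 | formaldehyde | C=O
A3 | alternative 1 | dimethyl 2,3-trans-2-[3-(tert-butyldimethylsilyloxy)-4-methoxyphenyl]-3-[(tert-butyldimethylsilyloxy)methyl]tetrahydrofuran-4,4-dicarboxylate | COC(=O)C1(C(=O)OC)CO[C@H](c2ccc(OC)c(O[Si](C)(C)C(C)(C)C)c2)[C@H]1CO[Si](C)(C)C(C)(C)C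
A4 | alternative 2 | trans-5-aryl-4-[(arylmethoxy)methyl]-3-diazooxolan-2-one, aryl = 3-(tert-butyldimethylsilyloxy)-4-methoxyphenyl | O=C1O[C@H](c2ccc(OC)c(O[Si](C)(C)C(C)(C)C)c2)[C@@H](COCc2ccc(OC)c(O[Si](C)(C)C(C)(C)C)c2)C1=[N+]=[N-]
A5 | alternative 2 | cis-fused 2,6-diaryl-3,7-dioxabicyclo[3.3.0]octan-8-one, new aryl group on the concave face | O=C1O[C@H](c3ccc(OC)c(O[Si](C)(C)C(C)(C)C)c3)[C@H]2CO[C@@H](c3ccc(OC)c(O[Si](C)(C)C(C)(C)C)c3)[C@@H]12
A6 | alternative 3 | (4R)-2-[3-(tert-butyldimethylsilyloxy)-4-methoxyphenyl]-4-[(E)-3-(pivaloyloxy)prop-1-enyl]-1,3-dioxolane, acetal carbon as a mixture | CC(C)(C)C(=O)OC/C=C/[C@@H]1COC(c2ccc(OC)c(O[Si](C)(C)C(C)(C)C)c2)O1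
A7 | alternative 3 | all-trans 2-[3-(tert-butyldimethylsilyloxy)-4-methoxyphenyl]-3-(pivaloyloxymethyl)tetrahydrofuran-4-carbaldehyde | O=C[C@@H]1CO[C@H](c2ccc(OC)c(O[Si](C)(C)C(C)(C)C)c2)[C@H]1COC(=O)C(C)(C)C
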